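**Plan**

- Locants (diterpenoid numbering): ring A = C1–C5 and C10; ring B = C5–C10; ring C = C8, C9, C11–C14; C15 = benzylic CH2 on C14; C19 = lactone C=O on C4; C20 = OCH2 on C10; β = the face of the C8 methyl.
- Cuts, in order: aryl O–CH3; the C19–O–C20 lactone with C4–CH3; C1–C2 and C5–C10 together; C3–C4 (vinyl) and C4–C19; C13–CH3; the cyclobutane of a nopinone; C14–C15 with C7–C8.
- Forward: ring C comes ready-made from (−)-verbenone (conjugate addition/benzylation, then cyclobutane cleavage); rings A and B close together in one cycloaddition; the lactone ring closes last, after reductive methylation.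
- Enabling feature: ring A carries C19 on C4 and C20 on C10, 1,3 across C5, and shares C5–C10 with ring B. It is therefore the adduct of a 2-(methoxycarbonyl)diene C2=C3–C4=C5 and a 2-substituted acrolein C1=C10–C20HO that hang from C8 and C9 of ring C.
- Stereochemistry: C9 from verbenone; C8 and C14 by attack anti to the gem-dimethyl bridge; C13 by equatorial methyl delivery; C5/C10 by the formyl-endo transition state on a chair-folded tether; C4 by equatorial methylation anti to the axial C20 arm.

Key step: step 8

Remark: the target is read as drawn, with the C15 arm on C14 cis to the C13 hydroxyl and trans to the C8 methyl (axial on ring C); compounds 1, 2 and 3 are taken as purchasable.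

**Route**

Step 1
Reactants: 1 (1S,5S)-(−)-verbenone; 2 (4-bromobut-1-yn-1-yl)trimethylsilane; 3 2,5-dimethoxybenzyl bromide
Product: 6 benzylated nopinone, via Grignard reagent 4 (not isolated), via magnesium enolate 5 (not isolated)
Conditions: 2, Mg, THF, rt; CuBr·SMe2 (10 mol%), 1, THF, −40 to 0 °C; then 3, DMPU, 0 °C to rt
Reagents that add atoms: none
Why: Copper-catalysed conjugate addition of the Grignard reagent to the β-methyl enone followed by C-benzylation of the resulting enolate (three-component conjugate addition/enolate alkylation) should set C8 and C14, because both reagents enter anti to the gem-dimethyl bridge and only the future C14 can enolise, the other α-carbon being a bridgehead.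

Step 2
Reactants: 6 benzylated nopinone
Product: 7 enol acetate
Conditions: BF3·OEt2, Zn(OAc)2, Ac2O, 0 °C to rt
Reagents that add atoms: acetic anhydride, CC(=O)OC(C)=O
Why: BF3-promoted heterolysis of the cyclobutane bond between the bridgehead α to the carbonyl and the gem-dimethyl carbon (Lewis-acid cyclobutane cleavage of nopinones) gives a boron enolate, trapped as the enol acetate, and a tertiary cation that loses a methyl proton to the isopropenyl group, so ring C emerges with C8, C9 and C14 untouched.

Step 3
Reactants: 7 enol acetate
Product: 8 ketone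
Conditions: MeLi (2.1 equiv), THF, −78 °C; AcOH, −78 °C
Reagents that add atoms: none
Why: Methyllithium cleaves the enol ester by acyl attack to the regiodefined C12–C13 lithium enolate, and kinetic protonation at C12 returns the ketone without ever enolising toward the epimerisable C14.

Step 4
Reactants: 8 ketone
Product: 9 tertiary carbinol
Conditions: CeCl3 (anhydrous), MeLi, THF, −78 °C; NH4Cl
Reagents that add atoms: methyllithium, [Li]C (used as methylcerium dichloride)
Why: 1,2-Addition of the non-basic organocerium reagent should deliver methyl from the β face, because the only open trajectory is equatorial attack on the chair with the C14 benzyl and C8 methyl equatorial (the other chair is blocked on one face by the syn-axial C8 methyl and on the other by the axial C14 benzyl), giving the 13β-methyl 13α-carbinol.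

Step 5
Reactants: 9 tertiary carbinol
Product: 10 ynoate
Conditions: CsF, CO2 (1 atm), DMSO, rt; then MeI
Reagents that add atoms: carbon dioxide, O=C=O; iodomethane, CI
Why: Fluoride cleaves the C(sp)–Si bond and the caesium acetylide is carboxylated by CO2 (fluoride-mediated carboxylation of an alkynylsilane), and iodomethane esterifies the caesium carboxylate in the same flask, which avoids a strong base next to the free carbinol.

Step 6
Reactants: 10 ynoate
Product: 11 allylic alcohol
Conditions: SeO2 (cat.), t-BuOOH, CH2Cl2, rt
Reagents that add atoms: tert-butyl hydroperoxide, CC(C)(C)OO (oxygen passed on through catalytic SeO2, O=[Se]=O)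
Why: Catalytic SeO2 allylic oxidation (ene reaction then [2,3]-sigmatropic shift) should hydroxylate the methyl of the isopropenyl group, the only electron-rich alkene with an accessible allylic CH3, and so installs the C20 oxygen while leaving the ynoate and the carbinol alone.

Step 7
Reactants: 11 allylic alcohol
Product: 13 dienoate, via stannyl enoate 12 (not isolated)
Conditions: Bu3SnH, Pd(PPh3)4 (5 mol%), THF, 0 °C; then vinyl bromide, CuI, DMF, 50 °C
Reagents that add atoms: vinyl bromide, C=CBr
Why: Palladium-catalysed syn-hydrostannation of the ynoate puts tin on the α-carbon and hydrogen on C5, and Stille coupling with vinyl bromide replaces tin with retention, so the chain on C5 ends trans to the new vinyl group (Z enoate), the geometry an s-cis diene with an outward tether requires.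

Step 8
Reactants: 13 dienoate
Product: 15 tricyclic aldehyde, via enal 14 (not isolated)
Conditions: MnO2 (activated), PhMe, rt; then BHT (cat.), 110 °C
Reagents that add atoms: none
Why: MnO2 oxidises only the allylic C20 alcohol to the 2-substituted acrolein 14, which on heating undergoes a concerted, asynchronous [4+2] cycloaddition with the C2=C3–C4=C5 dienoate; the closest known reaction type is the intramolecular Diels–Alder reaction of 1,7,9-decatrienals that carry the formyl group on the inner dienophile carbon. Ring A closes by the cycloaddition itself (bonds C1–C2 and C5–C10, suprafacial on both partners), and ring B closes through the same C5–C10 bond as the six-membered ring spanned by the four-carbon tether C6–C7–C8–C9 folding as a chair. C10 and C5 are set relative to each other by the formyl-endo (tether-exo) transition state, which puts C20 trans to H5 and so gives the trans ring fusion, and relative to the rest by C8 and C9, whose ring C bonds stay equatorial on the forming chair so that C20 ends axial on the β face, syn to the C8 methyl. The step needs endo over exo selectivity and an s-cis diene whose tether points outward: the first rests on secondary overlap of the formyl group and on the fact that either mode must place one C10 substituent syn-axial to the C8 methyl, the second on the Z enoate geometry fixed in step 7. The ester on C4 lowers the diene HOMO, which is why the dienophile is raised to the aldehyde level for this step only.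

Step 9
Reactants: 15 tricyclic aldehyde
Product: 16 hydroxy enoate
Conditions: NaBH4, MeOH/CH2Cl2, −20 °C
Reagents that add atoms: none
Why: NaBH4 reduces the neopentyl aldehyde far faster than the conjugated ester (chemoselective 1,2-reduction), returning C20 to the carbinol level needed for the lactone.

Step 10
Reactants: 16 hydroxy enoate
Product: 18 lactone dimethyl ether, via hydroxy ester 17 (not isolated)
Conditions: Li (3 equiv), NH3(l)/THF, t-BuOH (1 equiv), −78 °C; MeI, −78 to −33 °C; NH4Cl; then PPTS (cat.), PhMe, 60 °C
Reagents that add atoms: iodomethane, CI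
Why: Dissolving-metal reduction of the enoate gives the C4 ester enolate (Birch-type reductive alkylation), which iodomethane should attack from the equatorial α face, away from the axial C20 oxymethylene on C10, leaving the ester axial and 1,3-diaxial to C20 so that the δ-lactone closes under mild acid catalysis.

Step 11
Reactants: 18 lactone dimethyl ether
Product: 20 target hydroquinone CNP0148621.1, via quinone 19 (not isolated)
Conditions: (NH4)2Ce(NO3)6, MeCN/H2O, 0 °C; then aqueous Na2S2O4, EtOAc, rt, under argon
Reagents that add atoms: water, O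
Why: (NH4)2Ce(NO3)6 oxidises the 1,4-dimethoxyarene to the p-benzoquinone (oxidative demethylation) without touching the tertiary carbinol or the lactone, and dithionite reduces the quinone to the hydroquinone.

**Compound list**

1 | (1S,5S)-(−)-verbenone, (1S,5S)-4,6,6-trimethylbicyclo[3.1.1]hept-3-en-2-one | CC1=CC(=O)[C@H]2C[C@@H]1C2(C)C | starting material
2 | (4-bromobut-1-yn-1-yl)trimethylsilane | C[Si](C)(C)C#CCCBr | starting material
3 | 2-(bromomethyl)-1,4-dimethoxybenzene (2,5-dimethoxybenzyl bromide) | COc1ccc(OC)c(CBr)c1 | starting material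
4 | [4-(trimethylsilyl)but-3-yn-1-yl]magnesium bromide | C[Si](C)(C)C#CCC[Mg]Br | intermediate
5 | bromomagnesium C2–C3 enolate of 4-methyl-4-[4-(trimethylsilyl)but-3-ynyl]nopinone, butynyl chain anti to the gem-dimethyl bridge | C[C@@]1(CCC#C[Si](C)(C)C)[C@@H]2C[C@@H](C2(C)C)C(O[Mg]Br)=C1 | intermediate
6 | 3-(2,5-dimethoxybenzyl)-4,6,6-trimethyl-4-[4-(trimethylsilyl)but-3-ynyl]bicyclo[3.1.1]heptan-2-one; bridgeheads as in 1, C4 methyl syn and C4 butynyl anti to the C6 bridge, C3 benzyl anti to the bridge (cis to the butynyl chain) | C[C@@]1(CCC#C[Si](C)(C)C)[C@@H]2C[C@@H](C2(C)C)C(=O)[C@@H]1Cc1cc(OC)ccc1OC | intermediate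
7 | 1-acetoxy-6-(2,5-dimethoxybenzyl)-5-methyl-4-(prop-1-en-2-yl)-5-[4-(trimethylsilyl)but-3-ynyl]cyclohex-1-ene; benzyl trans to the C5 methyl and cis to the butynyl chain, isopropenyl cis to the C5 methyl | C[C@@]1(CCC#C[Si](C)(C)C)[C@@H](C(C)=C)CC=C(OC(C)=O)[C@@H]1Cc1cc(OC)ccc1OC | intermediate
8 | 2-(2,5-dimethoxybenzyl)-3-methyl-4-(prop-1-en-2-yl)-3-[4-(trimethylsilyl)but-3-ynyl]cyclohexan-1-one; benzyl trans to the C3 methyl, isopropenyl cis to it | C[C@@]1(CCC#C[Si](C)(C)C)[C@@H](C(C)=C)CCC(=O)[C@@H]1Cc1cc(OC)ccc1OC | intermediate
9 | 2-(2,5-dimethoxybenzyl)-1,3-dimethyl-4-(prop-1-en-2-yl)-3-[4-(trimethylsilyl)but-3-ynyl]cyclohexan-1-ol; C1 hydroxyl cis to the C2 benzyl, C1 methyl cis to the C3 methyl, rest as in 8 | C[C@@]1(CCC#C[Si](C)(C)C)[C@@H](C(C)=C)CC[C@](C)(O)[C@@H]1Cc1cc(OC)ccc1OC | intermediate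
10 | methyl pent-2-ynoate carrying at C5 the cyclohexyl unit of 9 (silyl group replaced by CO2CH3) | C[C@@]1(CCC#CC(=O)OC)[C@@H](C(C)=C)CC[C@](C)(O)[C@@H]1Cc1cc(OC)ccc1OC | intermediate
11 | as 10, with the isopropenyl group oxidised to 3-hydroxyprop-1-en-2-yl (C20 alcohol) | C[C@@]1(CCC#CC(=O)OC)[C@@H](C(CO)=C)CC[C@](C)(O)[C@@H]1Cc1cc(OC)ccc1OC | intermediate
12 | methyl (E)-2-(tributylstannyl)pent-2-enoate from 11; tin and the C5 hydrogen cis, ring-bearing chain cis to the ester | C[C@@]1(CC/C=C(/[Sn](CCCC)(CCCC)CCCC)C(=O)OC)[C@@H](C(CO)=C)CC[C@](C)(O)[C@@H]1Cc1cc(OC)ccc1OC | intermediate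
13 | methyl (Z)-2-vinylpent-2-enoate from 12 (2-(methoxycarbonyl)-1,3-diene; ring-bearing chain trans to the vinyl group), C20 alcohol free | C[C@@]1(CC/C=C(/C=C)C(=O)OC)[C@@H](C(CO)=C)CC[C@](C)(O)[C@@H]1Cc1cc(OC)ccc1OC | intermediate
14 | as 13, with the C20 alcohol oxidised to the 2-substituted acrolein | C[C@@]1(CC/C=C(/C=C)C(=O)OC)[C@@H](C(C=O)=C)CC[C@](C)(O)[C@@H]1Cc1cc(OC)ccc1OC | intermediate
15 | trans-anti-trans tricyclic aldehyde: methyl ester on C4 of a C3=C4 enoate, 10β-formyl, 5α-H, 8β-methyl, 9α-H, 13α-hydroxy-13β-methyl, 14α-(2,5-dimethoxybenzyl) | C[C@@]12CC[C@@H]3[C@](C=O)(CCC=C3C(=O)OC)[C@H]1CC[C@](C)(O)[C@@H]2Cc1cc(OC)ccc1OC | intermediate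
16 | as 15, with the 10β-formyl group reduced to 10β-hydroxymethyl | C[C@@]12CC[C@@H]3[C@](CO)(CCC=C3C(=O)OC)[C@H]1CC[C@](C)(O)[C@@H]2Cc1cc(OC)ccc1OC | intermediate
17 | saturated ester from 16: 4α-methyl, 4β-methoxycarbonyl (axial), 10β-hydroxymethyl | C[C@@]12CC[C@@H]3[C@](CO)(CCC[C@]3(C)C(=O)OC)[C@H]1CC[C@](C)(O)[C@@H]2Cc1cc(OC)ccc1OC | intermediate
18 | 19,20-lactone of 17 (bis-methyl ether of the target) | C[C@@]12CC[C@@H]3[C@]4(CCC[C@]3(C)C(=O)OC4)[C@H]1CC[C@](C)(O)[C@@H]2Cc1cc(OC)ccc1OC | intermediate
19 | 2-substituted 1,4-benzoquinone corresponding to 18 | C[C@@]12CC[C@@H]3[C@]4(CCC[C@]3(C)C(=O)OC4)[C@H]1CC[C@](C)(O)[C@@H]2CC1=CC(=O)C=CC1=O | intermediate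
20 | CNP0148621.1: 14α-(2,5-dihydroxybenzyl)-13α-hydroxy-13β-methyl 19,20-lactone | C[C@@]12CC[C@@H]3[C@]4(CCC[C@]3(C)C(=O)OC4)[C@H]1CC[C@](C)(O)[C@@H]2Cc1cc(O)ccc1O | target

**Count and risks**

Total steps: 11. Longest linear sequence: 11 steps (1 to 20).

Step 8. What may go wrong: dienoate 13, a 2-(methoxycarbonyl)diene, is lost to Diels–Alder dimerisation while it is isolated and handled. During the hot stage the exo (cis-fusing) pathway and oligomerisation of 14 can also compete, because the C4 ester lowers the diene HOMO. Fallback (sets out from 11, comes back at 15): the diene is made last and only in the presence of its dienophile. Hydrostannation of 11 as in step 7 is stopped at stannane 12, which is isolated. MnO2 oxidises its allylic alcohol to the stannyl enal F1, which carries no diene and can be stored. Stille coupling of F1 with vinyl bromide (Pd(PPh3)4, CuI, DMF, dilute, 50 °C, then 100 °C) releases 14 in solution, where it should cyclise to 15 as it forms (Stille coupling/intramolecular Diels–Alder cascade).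

Step 4. What may go wrong: poor facial selectivity of the methyl transfer if the ketone reacts through the other chair, which would give the C13 epimer. Fallback (sets out from 20 as obtained together with its C13 epimer F2, comes back at 19): C13 is a spectator in steps 5 to 11, so an epimeric mixture is carried to the end and corrected there. Catalytic TsOH in CH2Cl2 should ionise the tertiary carbinol of 20 and of F2 to the same C13 cation. The C2' phenol oxygen, held under the α face by the axial C15 arm, can then only close the cis-fused 6-hydroxychroman F3. FeCl3 in aqueous methanol opens F3 oxidatively (tocopherol to tocopherylquinone type) to quinone 19 with the C13–O bond intact, and the dithionite stage of step 11 gives 20 as a single C13 epimer.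

Step 2. What may go wrong: acetylation of the electron-rich dimethoxyarene or capture of the tertiary cation by acetate under BF3/Ac2O, and loss of the C14 configuration by acid-catalysed enolisation. Fallback (sets out from 6, comes back at 8): halide-mediated opening without an acylating agent. Iodotrimethylsilane made in the flask from Me3SiCl and NaI in MeCN at 0 °C opens the cyclobutane to the silyl enol ether tertiary iodide F4. Aqueous work-up gives iodo ketone F5 (protonation at C12). DBU in toluene eliminates HI toward a methyl group to give ketone 8 directly, so that step 3 is not needed.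

Further compounds
F1 | step 8 | methyl (E)-2-(tributylstannyl)pent-2-enoate of 12 with the C20 alcohol oxidised to the 2-substituted acrolein | C[C@@]1(CC/C=C(/[Sn](CCCC)(CCCC)CCCC)C(=O)OC)[C@@H](C(C=O)=C)CC[C@](C)(O)[C@@H]1Cc1cc(OC)ccc1OC
F2 | step 4 | C13 epimer of 20 (13β-hydroxy-13α-methyl) | C[C@@]12CC[C@@H]3[C@]4(CCC[C@]3(C)C(=O)OC4)[C@H]1CC[C@@](C)(O)[C@@H]2Cc1cc(O)ccc1O
F3 | step 4 | cis-fused 6-hydroxychroman: C13–O–C2' cyclic ether of 20, C13 methyl β | C[C@@]12CC[C@@H]3[C@]4(CCC[C@]3(C)C(=O)OC4)[C@H]1CC[C@]5(C)Oc6ccc(O)cc6C[C@H]25
F4 | step 2 | trimethylsilyl enol ether (C12=C13) of the ring-opened ketone carrying a 2-iodopropan-2-yl group on C9 | C[C@@]1(CCC#C[Si](C)(C)C)[C@@H](C(C)(C)I)CC=C(O[Si](C)(C)C)[C@@H]1Cc1cc(OC)ccc1OC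
F5 | step 2 | 2-(2,5-dimethoxybenzyl)-4-(2-iodopropan-2-yl)-3-methyl-3-[4-(trimethylsilyl)but-3-ynyl]cyclohexan-1-one, configuration as in 8 | C[C@@]1(CCC#C[Si](C)(C)C)[C@@H](C(C)(C)I)CCC(=O)[C@@H]1Cc1cc(OC)ccc1OC
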